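**Retrosynthetic overview**

1. Labdane numbering is used throughout (ring A = C1–C5, C10; ring B = C5–C10; chain C11–C12; butenolide C13–C16; β = the face of the C10 methyl). The strategy rests on ring B: its oxygens at C6 and C9 and its methyls at C8 and C10 are those of 2,6-dimethyl-1,4-benzoquinone, whose C5=C10 double bond is the dienophile for a diene that brings C1–C4 with the C4 gem-dimethyl group.
2. The target is opened to the 6α,9α-diol (late O-acetylation), then to a (Z)-13-iodo allylic alcohol (butenolide, the last ring, closed by carbonylative lactonisation), then to a terminal alkyne on C12.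
3. The C11–C12 bond comes from opening a 9α,11-spiro-epoxide with a propargyl anion. The epoxide comes from α-face epoxidation of an exocyclic C9=C11 alkene, and the 6α-hydroxyl from dissolving-metal reduction of the C6 ketone.
4. The 9-methylene-6-ketone comes from the saturated trans-fused 6,9-dione (C6 masked as a silyl enol ether, C9 methylenated), which comes from the trans-fused enedione by hydrogenation and C8 equilibration.
5. The enedione comes from the quinone and 4-methylpenta-1,3-diene by a catalytic enantioselective Diels–Alder reaction (bonds C10–C1 and C4–C5) and C5 epimerisation. Ring order: ring B is the carbocycle of the quinone, ring A is closed onto it, the butenolide is closed last.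

Key step: step 2

Assumption: the diphenylprolinol enantiomer is chosen so that the derived cation leaves open the quinone face that leads to the (4aS,8aS) series; a trial cycloaddition would establish the sense.

**Route**

Step 1
Reactants: 1 diphenylprolinol; 2 o-tolylboronic acid
Product: 3 3,3-diphenyl-1-(o-tolyl)tetrahydro-1H,3H-pyrrolo[1,2-c][1,3,2]oxazaborole
Conditions: toluene, reflux, Dean–Stark (−H2O); kept as a toluene stock solution
Reagents that add atoms: none
Why: Condensation of the 1,2-amino alcohol with the boronic acid under azeotropic removal of water gives the B-aryl oxazaborolidine (cyclic aminoboronate formation) without touching the stereocentre of 1.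

Step 2
Reactants: 4 2,6-dimethyl-1,4-benzoquinone; 5 4-methylpenta-1,3-diene
Product: 7 trans-fused enedione (4aS,8aS)-2,5,5,8a-tetramethyl-4a,5,8,8a-tetrahydronaphthalene-1,4-dione, via cis-fused adduct 6 (not isolated)
Conditions: 3 (20 mol %, enantiomer matched to the required C10 configuration), Tf2NH (18 mol %), CH2Cl2, −78 → −20 °C, 5 (5 equiv), sealed vessel; then DBU (0.3 equiv), 0 °C → rt
Reagents that add atoms: none
Why: Protonation of 3 gives the oxazaborolidinium cation, which binds the more basic and unhindered C6 carbonyl of 4 (the one flanked by two C–H) and activates the C5=C10 bond for a concerted, asynchronous Diels–Alder (4+2) cycloaddition with 5; the closest known type is the cationic-oxazaborolidine-catalysed cycloaddition of methyl-substituted benzoquinones with acyclic dienes. Ring A is closed in one event that is suprafacial on both partners, forming C10–C1 and C4–C5 and giving the cis ring fusion of 6. Regiochemistry follows from binding at the C6 carbonyl, which makes C10 the β-carbon that takes the unsubstituted diene terminus (largest HOMO coefficient), and sterics agree because the dimethyl terminus avoids the methyl-bearing C10. The configuration at C10 is set by the catalyst, which holds the quinone by the carbonyl and the adjacent C5–H and shields one face with an aryl group, so the diene adds to the open face; C5 is first set cis by the suprafacial addition and is then equilibrated by DBU through the C6 enolate to the trans fusion, while the quaternary C10 can neither epimerise nor allow aromatisation. The step needs mono-addition, this regiochemistry and face selectivity: after the first addition the second quinone double bond is a hindered, deactivated enedione alkene, and the sluggish Z-methyl diene is met with excess diene, long reaction time and, if needed, activation of 3 with AlBr3 in place of the acid.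

Step 3
Reactants: 7 trans-fused enedione
Product: 9 saturated trans-fused dione (2R,4aS,8aS)-2,5,5,8a-tetramethyloctahydronaphthalene-1,4-dione (8α-methyl), via 8β-methyl dione 8 (not isolated)
Conditions: H2 (3 atm), 10% Pd/C, EtOAc, rt; filter; then NaOMe (0.2 equiv), MeOH, rt
Reagents that add atoms: none
Why: Heterogeneous hydrogenation saturates the ring A alkene and the electron-poor enedione alkene, and methoxide then equilibrates C8 (α to the C9 ketone) to the equatorial 8α-methyl, because the axial 8β-methyl of 8 is 1,3-diaxial to the C10 methyl; the trans ring fusion is the stable one under the same base.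

Step 4
Reactants: 9 saturated trans-fused dione
Product: 10 6-(tert-butyldimethylsilyloxy)-Δ6 enol ether of 9 (C9 ketone free)
Conditions: LiN(i-Pr)2 (1.1 equiv), THF, −78 °C; then TBSOTf (1.2 equiv), −78 → 0 °C
Reagents that add atoms: tert-butyldimethylsilyl trifluoromethanesulfonate (TBSOTf), CC(C)(C)[Si](C)(C)OS(=O)(=O)C(F)(F)F
Why: Kinetic deprotonation by the hindered amide takes the accessible C7 methylene proton (C5–H and C8–H are tertiary and shielded, C10 is quaternary), and O-silylation of the enolate masks the C6 ketone as its silyl enol ether (regioselective enol silylation).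

Step 5
Reactants: 10 silyl enol ether
Product: 12 9-methylene-6-ketone (3R,4aS,8aS)-3,4a,8,8-tetramethyl-4-methylideneoctahydronaphthalen-1(2H)-one, via β-hydroxysilane 11 (not isolated)
Conditions: Me3SiCH2Li (3 equiv), CeCl3 (3 equiv), THF, −78 → 0 °C; then 1 M HCl, THF, rt
Reagents that add atoms: (trimethylsilyl)methyllithium, [Li]C[Si](C)(C)C
Why: The weakly basic organocerium reagent adds to the crowded, enolisable C9 ketone and acid then eliminates the β-hydroxysilane to the exocyclic C9=C11 alkene (Peterson olefination) while hydrolysing the enol ether back to the C6 ketone; the C9 configuration of 11 is lost in the elimination.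

Step 6
Reactants: 12 9-methylene-6-ketone
Product: 13 6α-alcohol (1S,3R,4aS,8aS)-3,4a,8,8-tetramethyl-4-methylidenedecahydronaphthalen-1-ol
Conditions: Li (excess), NH3(l), THF, MeOH, −78 → −33 °C; then NH4Cl
Reagents that add atoms: none
Why: Dissolving-metal reduction goes through the ketyl and a carbanion that is protonated to the more stable equatorial 6α-alcohol (a 6β-hydroxyl would be syn-axial to the C4 and C10 methyls), the usual outcome for ketones whose axial face carries two syn-axial methyl groups; the isolated alkene is inert.

Step 7
Reactants: 13 6α-alcohol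
Product: 14 9α,11-spiro-epoxide (oxirane oxygen on the α face of C9, C11 β)
Conditions: mCPBA (1.3 equiv), NaHCO3, CH2Cl2, 0 °C
Reagents that add atoms: mCPBA, O=C(OO)c1cccc(Cl)c1
Why: Peracid epoxidation (Prilezhaev reaction) of the exocyclic alkene should occur from the α face, anti to the axial C10 methyl on the neighbouring carbon, which places the oxygen axial (9α) and C11 equatorial and so sets C9.

Step 8
Reactants: 14 9α,11-spiro-epoxide; 15 1-(trimethylsilyl)prop-1-yne
Product: 17 6α,9α-diol with a but-3-ynyl chain on C9 (C11–C12–C13≡C14H), via silylated alkyne 16 (not isolated)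
Conditions: 15 (4 equiv), n-BuLi (3.8 equiv), THF, −78 → 0 °C; then 14, DMPU, 0 °C → rt; then K2CO3, MeOH, rt
Reagents that add atoms: none
Why: The propargylic lithium reagent from 15 opens the 2,2-disubstituted epoxide by SN2 attack at the unsubstituted C11, so the C9–O bond and the 9α configuration are untouched, and methanolic carbonate then removes the alkynyl silyl group (epoxide alkylation, then protodesilylation).

Step 9
Reactants: 17 terminal alkyne diol
Product: 18 propargylic alcohol (6α,9α,15-triol, C13≡C14–C15H2OH)
Conditions: n-BuLi (3.3 equiv), THF, −78 → 0 °C; then (CH2O)n, 0 °C → rt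
Reagents that add atoms: formaldehyde (from paraformaldehyde), C=O
Why: The lithium acetylide of the trilithiated substrate adds to formaldehyde (acetylide hydroxymethylation), the two alkoxides being spectators.

Step 10
Reactants: 18 propargylic alcohol
Product: 19 (Z)-13-iodo allylic alcohol (C13(I)=C14H–C15H2OH, iodine cis to the hydroxymethyl group)
Conditions: NaAlH2(OCH2CH2OMe)2 (Red-Al, 5 equiv), THF, 0 °C → rt; then EtOAc, then I2, −78 → 0 °C
Reagents that add atoms: iodine, II
Why: The propargylic alkoxide directs trans-hydroalumination, with hydride delivered to C14 and aluminium to C13 in a five-membered alkoxyalanate, and iodinolysis with retention gives the (Z)-3-iodoallylic alcohol.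

Step 11
Reactants: 19 (Z)-13-iodo allylic alcohol
Product: 20 6α,9α-dihydroxylabd-13-en-16,15-olide (butenolide diol)
Conditions: Pd(PPh3)4 (5 mol %), CO (1 atm), K2CO3, THF, 50 °C
Reagents that add atoms: carbon monoxide, [C-]#[O+]
Why: Oxidative addition of zerovalent palladium into the vinyl iodide, CO insertion and capture of the acylpalladium by the cis hydroxymethyl group (carbonylative lactonisation) close the butenolide with its carbonyl carbon C16 on C13; the five-membered closure by the primary alcohol outpaces attack by the hindered ring hydroxyls.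

Step 12
Reactants: 20 butenolide diol
Product: 21 target, (5S,6S,8R,9R,10S)-6-acetoxy-9-hydroxylabd-13-en-16,15-olide
Conditions: Ac2O (1.5 equiv), pyridine, DMAP (cat.), CH2Cl2, 0 °C → rt
Reagents that add atoms: acetic anhydride, CC(=O)OC(C)=O
Why: DMAP-catalysed acylation (selective esterification) takes the secondary equatorial 6α-hydroxyl only, the tertiary 9α-hydroxyl flanked by C8 and C10 being inert under these conditions.

**Compound list**

1 | diphenylprolinol, diphenyl(pyrrolidin-2-yl)methanol (one enantiomer; the SMILES omit the configuration of 1 and 3) | OC(c1ccccc1)(c1ccccc1)C1CCCN1 | starting material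
2 | o-tolylboronic acid | Cc1ccccc1B(O)O | starting material
3 | 3,3-diphenyl-1-(o-tolyl)tetrahydro-1H,3H-pyrrolo[1,2-c][1,3,2]oxazaborole (catalyst precursor) | Cc1ccccc1B1OC(c2ccccc2)(c2ccccc2)C2CCCN12 | intermediate
4 | 2,6-dimethyl-1,4-benzoquinone | CC1=CC(=O)C=C(C)C1=O | starting material
5 | 4-methylpenta-1,3-diene | C=CC=C(C)C | starting material
6 | cis-fused adduct, (4aR,8aS)-2,5,5,8a-tetramethyl-4a,5,8,8a-tetrahydronaphthalene-1,4-dione (5β-H, 10β-Me) | O=C1C=C(C)C(=O)[C@@]2(C)CC=CC(C)(C)[C@@H]12 | intermediate
7 | trans-fused enedione, (4aS,8aS)-2,5,5,8a-tetramethyl-4a,5,8,8a-tetrahydronaphthalene-1,4-dione (5α-H, 10β-Me) | O=C1C=C(C)C(=O)[C@@]2(C)CC=CC(C)(C)[C@H]12 | intermediate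
8 | 8β-methyl dione, (2S,4aS,8aS)-2,5,5,8a-tetramethyloctahydronaphthalene-1,4-dione | O=C1C[C@H](C)C(=O)[C@@]2(C)CCCC(C)(C)[C@H]12 | intermediate
9 | 8α-methyl dione, (2R,4aS,8aS)-2,5,5,8a-tetramethyloctahydronaphthalene-1,4-dione | O=C1C[C@@H](C)C(=O)[C@@]2(C)CCCC(C)(C)[C@H]12 | intermediate
10 | 6-(tert-butyldimethylsilyloxy)-Δ6 enol ether of 9 (5α-H, 8α-Me, 10β-Me, C9 ketone) | CC(C)(C)[Si](C)(C)OC1=C[C@@H](C)C(=O)[C@@]2(C)CCCC(C)(C)[C@H]12 | intermediate
11 | 9β-hydroxy-9α-(trimethylsilylmethyl) adduct of 10 (expected major C9 epimer) | CC(C)(C)[Si](C)(C)OC1=C[C@@H](C)[C@@](O)(C[Si](C)(C)C)[C@@]2(C)CCCC(C)(C)[C@H]12 | intermediate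
12 | 9-methylene-6-ketone, (3R,4aS,8aS)-3,4a,8,8-tetramethyl-4-methylideneoctahydronaphthalen-1(2H)-one | O=C1C[C@@H](C)C(=C)[C@@]2(C)CCCC(C)(C)[C@H]12 | intermediate
13 | 6α-alcohol, (1S,3R,4aS,8aS)-3,4a,8,8-tetramethyl-4-methylidenedecahydronaphthalen-1-ol | O[C@H]1C[C@@H](C)C(=C)[C@@]2(C)CCCC(C)(C)[C@H]12 | intermediate
14 | 9α,11-spiro-epoxide of 13 (6α-OH, 8α-Me, epoxide oxygen α) | O[C@H]1C[C@@H](C)[C@]3(CO3)[C@@]2(C)CCCC(C)(C)[C@H]12 | intermediate
15 | 1-(trimethylsilyl)prop-1-yne | CC#C[Si](C)(C)C | starting material
16 | 6α,9α-diol with 4-(trimethylsilyl)but-3-ynyl chain on C9 | O[C@H]1C[C@@H](C)[C@](O)(CCC#C[Si](C)(C)C)[C@@]2(C)CCCC(C)(C)[C@H]12 | intermediate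
17 | 6α,9α-diol with but-3-ynyl chain on C9 | O[C@H]1C[C@@H](C)[C@](O)(CCC#C)[C@@]2(C)CCCC(C)(C)[C@H]12 | intermediate
18 | 6α,9α,15-triol with 5-hydroxypent-3-ynyl chain on C9 | O[C@H]1C[C@@H](C)[C@](O)(CCC#CCO)[C@@]2(C)CCCC(C)(C)[C@H]12 | intermediate
19 | (Z)-13-iodo-13-ene-6α,9α,15-triol | O[C@H]1C[C@@H](C)[C@](O)(CC/C(I)=C/CO)[C@@]2(C)CCCC(C)(C)[C@H]12 | intermediate
20 | 6α,9α-dihydroxylabd-13-en-16,15-olide | O[C@H]1C[C@@H](C)[C@](O)(CCC2=CCOC2=O)[C@@]2(C)CCCC(C)(C)[C@H]12 | intermediate
21 | (5S,6S,8R,9R,10S)-6-acetoxy-9-hydroxylabd-13-en-16,15-olide (CNP0205088.2) | CC(=O)O[C@H]1C[C@@H](C)[C@](O)(CCC2=CCOC2=O)[C@@]2(C)CCCC(C)(C)[C@H]12 | target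

**Step count and risk**

Total step count: 12 (11 on the carbon path, 1 for the catalyst precursor).
Longest linear sequence: 11 steps (4 → 21, steps 2–12).

Steps most likely to fail:

Step 2. The Z-methyl group of 5 disfavours the s-cis conformer, so the cycloaddition may be slow; the strong acid may oligomerise the diene; and face discrimination at the trisubstituted dienophile may be insufficient. Fallback, setting out from 4 and 5: the cycloaddition is run without the chiral catalyst (BF3·OEt2 at low temperature, or neat at 12–15 kbar) to give the racemic cis-fused adduct F1, which DBU epimerises to the racemic trans-fused enedione F2. Preparative chromatography on a chiral stationary phase then gives the (4aS,8aS) enantiomer, and the route is rejoined at 7.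

Step 8. The crowded C11 may resist attack by the carbanion, the basic reagent may instead isomerise the epoxide to an allylic alkoxide by removing the C8 proton, or lithium salts may trigger a Meinwald rearrangement. Fallback, setting out from 14: the epoxide is opened at C11 by the soft, non-basic nucleophile PhSeNa (from PhSeSePh and NaBH4, EtOH) to the β-hydroxy selenide F3. The C11 radical generated from it (Bu3SnH, AIBN, benzene, 80 °C) adds to α-methylene-γ-butyrolactone (Giese addition) to give the saturated α-substituted lactone F4 as a mixture at C13. α-Selenenylation (LiN(i-Pr)2 in excess, PhSeCl) gives the α-phenylselanyl lactone F5, and oxidation with H2O2 followed by selenoxide syn-elimination into the ring gives the butenolide. The route is rejoined at 20, so steps 9–11 are not needed.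

Step 5. The enol ether makes the C8 proton (α to the ketone and allylic) more acidic, so enolisation may outrun addition at the crowded C9 carbonyl, or the enol ether may be lost before the addition. Fallback, setting out from 9: LiBH(s-Bu)3 (THF, −78 °C) reduces only the C6 ketone, by equatorial attack from the open α face, to the 6β-hydroxy ketone F6. Wittig methylenation of the C9 ketone with excess Ph3P=CH2 (toluene, 90 °C; C6 is protected as its alkoxide) gives the 6β-hydroxy exocyclic alkene F7, and Dess–Martin oxidation rejoins the route at 12.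

Further compounds
F1 | step 2 | racemic cis-fused adduct (racemate of 6) | O=C1C=C(C)C(=O)[C@@]2(C)CC=CC(C)(C)[C@@H]12.O=C1C=C(C)C(=O)[C@]2(C)CC=CC(C)(C)[C@H]12
F2 | step 2 | racemic trans-fused enedione (racemate of 7) | O=C1C=C(C)C(=O)[C@@]2(C)CC=CC(C)(C)[C@H]12.O=C1C=C(C)C(=O)[C@]2(C)CC=CC(C)(C)[C@@H]12
F3 | step 8 | 6α,9α-diol with phenylselanylmethyl group on C9 (C11–SePh) | O[C@H]1C[C@@H](C)[C@](O)(C[Se]c3ccccc3)[C@@]2(C)CCCC(C)(C)[C@H]12
F4 | step 8 | 6α,9α-dihydroxylabdan-16,15-olide (saturated lactone, C13 epimers) | O[C@H]1C[C@@H](C)[C@](O)(CCC3CCOC3=O)[C@@]2(C)CCCC(C)(C)[C@H]12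
F5 | step 8 | 13-(phenylselanyl) derivative of the saturated lactone | O[C@H]1C[C@@H](C)[C@](O)(CCC3([Se]c4ccccc4)CCOC3=O)[C@@]2(C)CCCC(C)(C)[C@H]12
F6 | step 5 | 6β-hydroxy-9-ketone (5α-H, 8α-Me, 10β-Me) | O[C@@H]1C[C@@H](C)C(=O)[C@@]2(C)CCCC(C)(C)[C@H]12
F7 | step 5 | 6β-hydroxy-9-methylene compound (6-epimer of 13) | O[C@@H]1C[C@@H](C)C(=C)[C@@]2(C)CCCC(C)(C)[C@H]12
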